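The constants used here were set for the occasion; what happens was integrated by code.

**Next run.** A factor of 153 separated the two captures in this flask as I reckoned them: the second nucleophile taken at its charge took up intermediate that much faster than first nucleophile taken at its solubility, so my decision on the next charges hung on when that reagent would end.

    solid first nucleophile ⇌ first nucleophile, rate k1*(cs1 - [first nucleophile]) while solid is left; crystals form when [first nucleophile] > cs1 (cs1 = 14 mM, k1 = 0.28 min⁻¹)
    second nucleophile + intermediate → other capture product (k2 = 180 M⁻¹ min⁻¹)
    second nucleophile → decomposed reagent (k3 = 0.0014 min⁻¹)
    first nucleophile + intermediate → target (k4 = 5.8 M⁻¹ min⁻¹)
    substrate → intermediate (k5 = 0.0063 min⁻¹)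

substrate 0.069 M; second nucleophile 0.0690 M; solid first nucleophile 0.104 M; time 20 h

- given per volume of solution although it is solid: solid first nucleophile
- at the start none of the solid first nucleophile is in solution
- run time (flask): 20 h

- target at 20 h, in percent of the substrate charged
- the change that raises the amount of target at 20 h, in percent of the substrate charged most ("none" if none brings more than 2 percentage points) (south / east / west / none)
- amount of target at 20 h, in percent of the substrate charged, after east

- south: doubling the dissolution coefficient of step 1, all else as stated
- east: doubling the amount of second nucleophile, all else as stated
- west: doubling the solubility in step 1, all else as stated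

**My reckoning.** I counted every intermediate as taken by the second nucleophile, so that d[second nucleophile]/dt = −0.0014 min⁻¹[second nucleophile] − 0.0063 min⁻¹[substrate], with [substrate] falling exponentially. This linear equation integrates in closed form. With 0.00490 min⁻¹ as the difference of the constants, [second nucleophile] reaches zero where exp(−0.00490 min⁻¹·t) = 1 − (0.00490 min⁻¹/0.0063 min⁻¹)·(charged second nucleophile/charged substrate). For this flask I reckoned that moment at 5.12 h. The substrate unconverted at that moment is the escaped share, 14.5% of the charge.

**The decision.** The escaped amount, 0.00998 M, was smaller than the solid charge, and the pseudo-first-order constant of intermediate with first nucleophile at its solubility, 0.0812 min⁻¹, was larger than the 0.0063 min⁻¹ of substrate. So I took target as about 14.5% and expected neither faster dissolution nor higher solubility to gain 2 percentage points. Doubling the second nucleophile turned the right-hand side negative, −0.556, which gave no zero and no escaped share, leaving target to a slow leak. I decided to change nothing.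

**The result.** The forecast gave 14.9% (range 14% to 16%), 0.66% after doubling and best change none, on the ground that “slow decomposition leaves it about 15% short of the substrate”. The simulation gave 14.8%, 0.654% after doubling and best change none, with doubled solubility adding 0.39 points.

**One reason.** The flask's target stood 0.30 points above my 14.5%. Capture by the second nucleophile is the main reason for the missing target, but decomposition is part of why target stood as high as it did: the run without that loss gave 2.41%.

**Second flask.** With 0.28 M of substrate, the escaped share came to 76.1%, or 0.213 M, exceeding the solid charge, which covers 37.1% of that substrate. That neighbour flask gave target 37.1%, other capture product 23.9% and intermediate 38.9%.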